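(The earlier runs and the new flask were generated by integration on assumed constants.)

As planner of the north-west run, I had one choice to make for Z → G over the catalyst L: keep the south charge of Z and the 26 min limit and raise c(L) to 7.30 × 10⁻⁴ M, or run longer at the old c(L).

| setting | south | west | north | south-west | north-west |
|---|---|---|---|---|---|
| Z | 0.150 M | 0.0600 M | 0.450 M | 0.150 M | 0.150 M |
| L | 3.00 × 10⁻⁴ M | 3.00 × 10⁻⁴ M | 3.00 × 10⁻⁴ M | 4.50 × 10⁻⁴ M | 7.30 × 10⁻⁴ M |
| time |  |  |  |  | 26 min |

| south run: time / min | south run: [G] / M | west run: time / min | west run: [G] / M | north run: time / min | north run: [G] / M | south-west run: time / min | south-west run: [G] / M |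
|---|---|---|---|---|---|---|---|
| 1.5 | 0.0133 | 1.5 | 0.0100 | 1.5 | 0.0200 | 1.5 | 0.0159 |
| 4.5 | 0.0318 | 4.5 | 0.0205 | 4.5 | 0.0467 | 4.5 | 0.0419 |
| 8.6 | 0.0491 | 8.6 | 0.0319 | 8.6 | 0.0749 | 8.6 | 0.0602 |
| 14 | 0.0630 | 14 | 0.0384 | 14 | 0.0995 | 14 | 0.0770 |
| 19 | 0.0744 | 19 | 0.0418 | 19 | 0.1177 | 19 | 0.0868 |
| 26 | 0.0818 | 26 | 0.0447 | 26 | 0.1380 | 26 | 0.0945 |

(standard deviation of a reading: 8 × 10⁻⁴ M)

- the power of [Z] that the first rate follows, about the charge of the south run; measure it at two percent of Z made into G (one fixed amount of G, the same in the runs compared)
- the power of [L] that the first rate follows, about the charge of the south run; measure it at two percent of Z made into G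
- the west run starts with 0.0900 M less of Z than the south run, and with no G. Compared where both hold the same amount of Z, once fifteen percent of what the west run was charged with has turned into G, is the west run faster, slower or alike (within a tenth)?
- G in the north-west run at 26 min, as a share of the Z charged

- Overall: Z -> G, with L as catalyst.
- Constant volume, constant temperature.
- Bound and free are read together.
- An order is taken over about fifteen percent of the charge, up and down.

1. I reckoned with one quantity. The planned flask carries 1.14 M·s of catalyst-time, meaning c(L) as charged multiplied by the time run. If equal catalyst-time gives equal G at a fixed charge of Z, L can replace minutes.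

2. I tested this on the two runs that share c(Z). The south run read 0.0630 M at 14 min. The south-west run should match it at 9.33 min, and interpolating its readings gave 0.0625 M. The gap lay within the scatter of 8 × 10⁻⁴ M.

3. At the south c(L), the same catalyst-time needs 63.3 min, so I kept 26 min and raised c(L).

4. The south-west run ended at 0.702 M·s, less catalyst-time than planned, so I had to extrapolate. Its last two readings gave a slope, G gained over catalyst-time, of 2.44 /min, lower than the 4.36 /min of the interval before.

5. A straight line at the last slope gave 74.9 % of the Z charged. The slope had fallen between the two intervals, so I committed to a share below that.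

6. The forecast gave 71 % (range 66 % to 77 %), orders of 0.3 in Z and 0.95 in L, and the west run faster, holding that “the rate scales nearly with [L] and depends on L·t”; its central share lay below my straight line.

7. At its 1.14 M·s of catalyst-time the north-west run gave 69.1 %, lower than my straight line, with orders of 0.44 in Z and 1.0 in L, and the west run faster.

    L + Z ⇌ LZ, settled at all times (10.50 /M)
    LZ ⇌ G + L (132.6 /min, 192.0 /M/min)
    2 Z ⇌ Z2, settled at all times (59.80 /M)
    L + G ⇌ LG, settled at all times (21.30 /M)

Catalyst-time also held on the south-west run: half of the Z charged had turned at 13.4 min, which is 0.362 M·s, against 0.362 M·s from 20.1 min in the south run. The north-west run fell short of full conversion mainly because of the binding of 2 Z into Z2. The same run without that binding gives 87.9 % instead of 69.1 %, and the binding accounts for 61 % of what is missing.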